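(All constants are assumed; the rest is arithmetic.)

If the next plate was to make more D from L, I had to choose between more Q, more time and a stronger solution.

    G + Q → X + D (k1 = 70 M⁻¹ s⁻¹)
    Q ⇌ J (K2 = 1.5, k2 = 0.040 s⁻¹)
    L + Q → X + E (k3 = 23 M⁻¹ s⁻¹)
    E + Q → X + G (k4 = 190 M⁻¹ s⁻¹)
    E → Z (k5 = 0.034 s⁻¹)

| setting | green | amber |
|---|---|---|
| L | 20 mM | 20 mM |
| Q | 1.50 equiv | 1.00 equiv |
| time | 30 s | 30 s |

* which of the two there is more of at the end, green (Z / D)
* which of the two there is more of at the end, amber (Z / D)
* amount of D at the end, in percent of the L charged, green
* amount of D at the end, in percent of the L charged, amber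

Each exchange runs at its rate constant times its complex times c_Q, so c_Q sets the size of each rate and cancels from the ratio of any two exchange rates. I therefore took S = 3.04, the rate constant of G going to D over that of L going to E. This is a selectivity factor. I let E pass straight to G, because step 4 has 8.26 times the rate constant of step 3. With x the fraction of L left, the share of G is g = (x − x^S)/(S − 1), and c_Q does not appear in it.

Q was the limiting reagent, since green charged 1.50 equiv against the 3 equivalents that full conversion to D takes. Each G holds two exchanges and each D holds 3, so n equivalents spent give n = 3(1 − x) − g. Dropping x^S as a rough step gave x = (3 − n)/(3 + 1/(S − 1)).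

For green I got L at 43.0%, G at 17.3% and D at 39.7%. For amber I got L at 57.3% and D at 23.6%.

At the amber charges, the half-life of L by step 3 was 1.5 s against a run of 30 s, so more time looked useless. Step 2 alone gave Q a forward half-life of 17 s, slower than that. At the amber charges E had 20 s by step 5 against 0.18 s by step 4, so I expected D ahead of Z in both flasks. S holds no concentration, so my decision was to move the equivalents of Q and leave time and c_L.

The forecast named D in green and D in amber, with D lower than my figures at 35% and 18%, and it held that “Q is used up within a few seconds”.

The simulation gave D at 35.2% in green and 18.1% in amber, with Z at 4.31% and 5.40%.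

Green at 30.0 s held L at 41.1%. Through S that gives G at 16.9%, and the flask held 16.9%. My D for green stood 4.5 percentage points high, while E and Z, which I had not counted, held 6.84% there. The neighbour flask is green with 2.50 equiv of Q. The same count gives it L at 14.3% and D at 78.8%, and it held L at 14.9% and D at 74.2%. Its L through S gives G at 7.15%, and that neighbour flask held 7.38%.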